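**Plan**

1. Locants follow 1H-isochromene (O2, C1, C3, C4, C4a, C5 to C8, C8a). PMB = 4-methoxybenzyl, TBS = tert-butyldimethylsilyl, Ipc = isopinocampheyl.
2. Retrosynthetic cuts, in order: the three O–PMB bonds; O2–C3 (pyran ring); the C8 ketone back to a carbinol; C8–C8a together with C4a–C4 in one operation (open-chain 5-ynal 17 plus alkyne 5); the ester O–C(=O) bond at C6; C5–C4a (acetylide plus epoxide); C6–C7 (crotylboration).
3. Enabling feature: the tetrasubstituted C4a=C8a double bond of the carbocycle holds ring carbon C8 trans to side-chain carbon C4. This is the pattern of an anti addition of an aldehyde carbon and an alkynyl group across a C4a≡C8a triple bond. The resulting C8=O/C8a=C4a/C4≡C3 enynone then has C3 as δ-acceptor, six atoms from the C1 oxygen.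
4. Forward order: the chain is assembled first; the carbocycle closes in step 8 (C8–C8a); the pyran ring closes in step 10 (O2–C3); acid deprotection is last.
5. Stereochemistry: C6 and C7 (6R,7R; cis on the ring, anti in the open chain) are set together in step 4 by reagent-controlled (E)-crotylboration and are not touched again. The C8 carbinol centre made in step 8 is removed by oxidation.

Key step: step 8

Remark: commercial aqueous chloroacetaldehyde is assumed to be dried and distilled immediately before step 4; the target locants above are used for all intermediates.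

**Route**

Step 1
Reactants: 1 methyl 2,4-dihydroxy-6-methylbenzoate (methyl orsellinate)
Product: 2 methyl 2,4-bis[(4-methoxybenzyl)oxy]-6-methylbenzoate
Conditions: PMBCl, K2CO3, DMF, 60 °C
Reagents that add atoms: 4-methoxybenzyl chloride, COc1ccc(CCl)cc1
Why: Williamson etherification of both phenols, with warming to engage the hydrogen-bonded 2-hydroxyl.

Step 2
Reactants: 2 methyl 2,4-bis[(4-methoxybenzyl)oxy]-6-methylbenzoate
Product: 3 2,4-bis[(4-methoxybenzyl)oxy]-6-methylbenzoic acid
Conditions: KOH, DMSO/H2O, 90 °C; then 1 M HCl, 0 °C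
Reagents that add atoms: potassium hydroxide, [K+].[OH-]
Why: Saponification of the hindered 2,6-disubstituted ester with hot hydroxide in DMSO, conditions to which PMB ethers are inert.

Step 3
Reactants: 4 pent-4-ynoic acid
Product: 5 4-methoxybenzyl pent-4-ynoate
Conditions: PMBCl, K2CO3, DMF, 23 °C
Reagents that add atoms: 4-methoxybenzyl chloride, COc1ccc(CCl)cc1
Why: SN2 O-alkylation of the carboxylate, which masks the acid as an ester cleavable by mild acid and leaves the terminal alkyne free.

Step 4
Reactants: 6 chloroacetaldehyde; 7 (E)-but-2-ene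
Product: 10 (2S)-2-[(2S)-but-3-en-2-yl]oxirane, via (E)-crotyldiisopinocampheylborane 8 (not isolated), via chlorohydrin 9 (not isolated)
Conditions: 7, KOt-Bu, n-BuLi, THF, −78 to −45 °C; (−)-Ipc2BOMe, −78 °C; BF3·OEt2; then 6, −78 °C; then 3 M NaOH, 30% H2O2, 0 to 23 °C
Reagents that add atoms: none
Why: Brown crotylboration through a closed six-membered chair transition state, in which the (E)-crotyl geometry should give the anti C6/C7 relationship and the Ipc groups from (+)-α-pinene should direct attack to the si face of the aldehyde; the alkaline peroxide work-up oxidises boron and closes chlorohydrin 9 to the epoxide with retention at C6.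

Step 5
Reactants: 10 (2S)-2-[(2S)-but-3-en-2-yl]oxirane; 11 tert-butyldimethyl(prop-2-yn-1-yloxy)silane
Product: 13 (3S,4R)-8-(tert-butyldimethylsilyloxy)-3-methyloct-1-en-6-yn-4-ol, via lithium acetylide 12 (not isolated)
Conditions: 11, n-BuLi, THF, −78 °C; BF3·OEt2; then 10, −78 °C
Reagents that add atoms: none
Why: BF3-assisted SN2 opening of the terminal epoxide by the lithium acetylide at the unsubstituted carbon forms C5–C4a and leaves the C6–O stereocentre untouched.

Step 6
Reactants: 13 (3S,4R)-8-(tert-butyldimethylsilyloxy)-3-methyloct-1-en-6-yn-4-ol; 3 2,4-bis[(4-methoxybenzyl)oxy]-6-methylbenzoic acid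
Product: 16 (3S,4R)-8-(tert-butyldimethylsilyloxy)-3-methyloct-1-en-6-yn-4-yl 2,4-bis[(4-methoxybenzyl)oxy]-6-methylbenzoate, via acid chloride 14 (not isolated), via sodium alkoxide 15 (not isolated)
Conditions: 3, 1-chloro-N,N,2-trimethylprop-1-en-1-amine, CH2Cl2, 0 to 23 °C; 13, NaN(SiMe3)2, THF, −78 °C; combine, −78 to 23 °C
Reagents that add atoms: none
Why: Acylation of a preformed alkoxide by an acid chloride made under neutral conditions should overcome the hindrance of the 2,6-disubstituted benzoyl group, with retention at C6 because the C6–O bond is not broken.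

Step 7
Reactants: 16 (3S,4R)-8-(tert-butyldimethylsilyloxy)-3-methyloct-1-en-6-yn-4-yl 2,4-bis[(4-methoxybenzyl)oxy]-6-methylbenzoate
Product: 17 (2R,3R)-7-(tert-butyldimethylsilyloxy)-2-methyl-1-oxohept-5-yn-3-yl 2,4-bis[(4-methoxybenzyl)oxy]-6-methylbenzoate
Conditions: OsO4 (2 mol%), NaIO4, 2,6-lutidine, 1,4-dioxane/H2O, 23 °C
Reagents that add atoms: osmium tetroxide, O=[Os](=O)(=O)=O (delivers the oxygen atom); sodium periodate, [Na+].[O-]I(=O)(=O)=O (re-oxidant and oxygen source)
Why: Lemieux–Johnson cleavage, in which OsO4 should dihydroxylate the terminal alkene far faster than the alkyne or arenes and the lutidine buffer should protect the α-stereocentre of the β-acyloxy aldehyde from epimerisation and elimination.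

Step 8
Reactants: 17 (2R,3R)-7-(tert-butyldimethylsilyloxy)-2-methyl-1-oxohept-5-yn-3-yl 2,4-bis[(4-methoxybenzyl)oxy]-6-methylbenzoate; 5 4-methoxybenzyl pent-4-ynoate
Product: 18 (1R,6S)-4-[(tert-butyldimethylsilyloxy)methyl]-5-hydroxy-3-{5-[(4-methoxybenzyl)oxy]-5-oxopent-1-yn-1-yl}-6-methylcyclohex-3-en-1-yl 2,4-bis[(4-methoxybenzyl)oxy]-6-methylbenzoate (both C8 carbinol epimers)
Conditions: Pd2(dba)3·CHCl3 (5 mol%; dba = dibenzylideneacetone), PCy3 (20 mol%), 5 (2 equiv), MeOH/THF 2:1, 50 °C
Reagents that add atoms: none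
Why: Proposed new method: zerovalent palladium binds the internal alkyne of 17, and the η2-complex attacks the methanol-activated aldehyde carbon C8 through alkyne carbon C8a on the face opposite the metal (outer-sphere, anti), leaving a divalent alkenylpalladium methoxide at C4a; this should exchange methoxide for the acetylide of 5 (the Pd–OMe unit deprotonates the terminal alkyne, as in a copper-free Sonogashira coupling) and release 18 by reductive elimination. The closest known reaction type is the zerovalent-palladium-catalysed anti-selective cyclisation of 5-alkynals with aryl- and alkenylboronic acids in methanol, where a boronic acid plays the role given here to the terminal alkyne. The carbocycle closes in the 6-endo-dig mode, so both alkyne carbons become ring atoms and the new C4a=C8a double bond is endocyclic and tetrasubstituted, with C1 and C4 cis as the later pyran closure requires. The only new stereocentre, the C8 carbinol, is not controlled and is erased in step 9, while C6 and C7 lie outside the reacting centres and should survive the neutral conditions. The step needs endo over exo closure, which the three-atom tether between C8 and the proximal alkyne carbon should secure as it does in the boronic acid precedent, and it needs alkynyl transfer to outrun protonolysis of the alkenyl–palladium bond, which the excess of 5 and the weak acidity of methanol favour. The propargylic silyl ether and the homopropargylic ester are poor leaving groups, so ionisation to allenylpalladium species is not expected.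

Step 9
Reactants: 18 cyclohexenol (both C8 epimers)
Product: 19 (1R,6R)-4-[(tert-butyldimethylsilyloxy)methyl]-3-{5-[(4-methoxybenzyl)oxy]-5-oxopent-1-yn-1-yl}-6-methyl-5-oxocyclohex-3-en-1-yl 2,4-bis[(4-methoxybenzyl)oxy]-6-methylbenzoate
Conditions: Dess–Martin periodinane, CH2Cl2, 0 to 23 °C
Reagents that add atoms: none
Why: Dess–Martin oxidation of the secondary allylic alcohol under non-basic conditions should converge both C8 epimers on one enynone without β-elimination of the C6 ester.

Step 10
Reactants: 19 silyl-protected enynone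
Product: 21 (6R,7R)-3-{3-[(4-methoxybenzyl)oxy]-3-oxopropyl}-7-methyl-8-oxo-5,6,7,8-tetrahydro-1H-isochromen-6-yl 2,4-bis[(4-methoxybenzyl)oxy]-6-methylbenzoate, via hydroxymethyl ynenone 20 (not isolated)
Conditions: HF·pyridine, pyridine, THF, 0 to 23 °C; then AgOSO2CF3 (5 mol%), CH2Cl2, 23 °C
Reagents that add atoms: none
Why: Buffered HF cleaves only the primary silyl ether, and the freed C1 hydroxyl then adds to C3 in a silver-assisted 6-endo-dig oxa-Michael cycloisomerisation, the ring size being fixed because C3 is the δ-carbon of the enynone and C4 is not electrophilic.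

Step 11
Reactants: 21 tris-PMB-protected target
Product: 22 3-[(6R,7R)-6-(2,4-dihydroxy-6-methylbenzoyloxy)-7-methyl-8-oxo-5,6,7,8-tetrahydro-1H-isochromen-3-yl]propanoic acid (CNP0601844.1)
Conditions: CF3CO2H/CH2Cl2 1:9, pentamethylbenzene, 0 °C
Reagents that add atoms: none
Why: Acidolysis of the two aryl PMB ethers and the PMB ester, with the benzyl cations trapped by pentamethylbenzene in a Friedel–Crafts reaction; base is avoided because the β-acyloxy ketone would eliminate and aromatise.

**Compound list**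

1 | methyl 2,4-dihydroxy-6-methylbenzoate | COC(=O)c1c(C)cc(O)cc1O | starting material
2 | methyl 2,4-bis[(4-methoxybenzyl)oxy]-6-methylbenzoate | COC(=O)c1c(C)cc(OCc2ccc(OC)cc2)cc1OCc1ccc(OC)cc1 | intermediate
3 | 2,4-bis[(4-methoxybenzyl)oxy]-6-methylbenzoic acid | OC(=O)c1c(C)cc(OCc2ccc(OC)cc2)cc1OCc1ccc(OC)cc1 | intermediate
4 | pent-4-ynoic acid | C#CCCC(=O)O | starting material
5 | 4-methoxybenzyl pent-4-ynoate | C#CCCC(=O)OCc1ccc(OC)cc1 | intermediate
6 | chloroacetaldehyde | ClCC=O | starting material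
7 | (E)-but-2-ene | C/C=C/C | starting material
8 | (E)-crotyldiisopinocampheylborane (Ipc groups from (+)-α-pinene) | C/C=C/CB([C@@H]1C[C@@H]2C[C@H]([C@H]1C)C2(C)C)[C@@H]1C[C@@H]2C[C@H]([C@H]1C)C2(C)C | intermediate
9 | (2S,3S)-1-chloro-3-methylpent-4-en-2-ol | C=C[C@H](C)[C@H](O)CCl | intermediate
10 | (2S)-2-[(2S)-but-3-en-2-yl]oxirane | C=C[C@H](C)[C@H]1CO1 | intermediate
11 | tert-butyldimethyl(prop-2-yn-1-yloxy)silane | C#CCO[Si](C)(C)C(C)(C)C | starting material
12 | [3-(tert-butyldimethylsilyloxy)prop-1-yn-1-yl]lithium | [Li]C#CCO[Si](C)(C)C(C)(C)C | intermediate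
13 | (3S,4R)-8-(tert-butyldimethylsilyloxy)-3-methyloct-1-en-6-yn-4-ol | C=C[C@H](C)[C@H](O)CC#CCO[Si](C)(C)C(C)(C)C | intermediate
14 | 2,4-bis[(4-methoxybenzyl)oxy]-6-methylbenzoyl chloride | ClC(=O)c1c(C)cc(OCc2ccc(OC)cc2)cc1OCc1ccc(OC)cc1 | intermediate
15 | sodium (3S,4R)-8-(tert-butyldimethylsilyloxy)-3-methyloct-1-en-6-yn-4-olate | C=C[C@H](C)[C@H]([O-])CC#CCO[Si](C)(C)C(C)(C)C.[Na+] | intermediate
16 | (3S,4R)-8-(tert-butyldimethylsilyloxy)-3-methyloct-1-en-6-yn-4-yl 2,4-bis[(4-methoxybenzyl)oxy]-6-methylbenzoate | C=C[C@H](C)[C@H](OC(=O)c1c(C)cc(OCc2ccc(OC)cc2)cc1OCc1ccc(OC)cc1)CC#CCO[Si](C)(C)C(C)(C)C | intermediate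
17 | (2R,3R)-7-(tert-butyldimethylsilyloxy)-2-methyl-1-oxohept-5-yn-3-yl 2,4-bis[(4-methoxybenzyl)oxy]-6-methylbenzoate | O=C[C@H](C)[C@H](OC(=O)c1c(C)cc(OCc2ccc(OC)cc2)cc1OCc1ccc(OC)cc1)CC#CCO[Si](C)(C)C(C)(C)C | intermediate
18 | (1R,6S)-4-[(tert-butyldimethylsilyloxy)methyl]-5-hydroxy-3-{5-[(4-methoxybenzyl)oxy]-5-oxopent-1-yn-1-yl}-6-methylcyclohex-3-en-1-yl 2,4-bis[(4-methoxybenzyl)oxy]-6-methylbenzoate (carbinol epimers) | Cc1cc(OCc2ccc(OC)cc2)cc(OCc2ccc(OC)cc2)c1C(=O)O[C@@H]1CC(C#CCCC(=O)OCc2ccc(OC)cc2)=C(CO[Si](C)(C)C(C)(C)C)C(O)[C@@H]1C | intermediate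
19 | (1R,6R)-4-[(tert-butyldimethylsilyloxy)methyl]-3-{5-[(4-methoxybenzyl)oxy]-5-oxopent-1-yn-1-yl}-6-methyl-5-oxocyclohex-3-en-1-yl 2,4-bis[(4-methoxybenzyl)oxy]-6-methylbenzoate | Cc1cc(OCc2ccc(OC)cc2)cc(OCc2ccc(OC)cc2)c1C(=O)O[C@@H]1CC(C#CCCC(=O)OCc2ccc(OC)cc2)=C(CO[Si](C)(C)C(C)(C)C)C(=O)[C@@H]1C | intermediate
20 | (1R,6R)-4-(hydroxymethyl)-3-{5-[(4-methoxybenzyl)oxy]-5-oxopent-1-yn-1-yl}-6-methyl-5-oxocyclohex-3-en-1-yl 2,4-bis[(4-methoxybenzyl)oxy]-6-methylbenzoate | Cc1cc(OCc2ccc(OC)cc2)cc(OCc2ccc(OC)cc2)c1C(=O)O[C@@H]1CC(C#CCCC(=O)OCc2ccc(OC)cc2)=C(CO)C(=O)[C@@H]1C | intermediate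
21 | (6R,7R)-3-{3-[(4-methoxybenzyl)oxy]-3-oxopropyl}-7-methyl-8-oxo-5,6,7,8-tetrahydro-1H-isochromen-6-yl 2,4-bis[(4-methoxybenzyl)oxy]-6-methylbenzoate | Cc1cc(OCc2ccc(OC)cc2)cc(OCc2ccc(OC)cc2)c1C(=O)O[C@@H]1CC2=C(COC(CCC(=O)OCc3ccc(OC)cc3)=C2)C(=O)[C@@H]1C | intermediate
22 | 3-[(6R,7R)-6-(2,4-dihydroxy-6-methylbenzoyloxy)-7-methyl-8-oxo-5,6,7,8-tetrahydro-1H-isochromen-3-yl]propanoic acid | Cc1cc(O)cc(O)c1C(=O)O[C@@H]1CC2=C(COC(CCC(=O)O)=C2)C(=O)[C@@H]1C | target

**Step count and risks**

Total step count: 11. Longest linear sequence: 8 steps (steps 4 to 11; the branch through steps 1, 2 and 6 to 11 is equally long).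

Most likely to fail:

Step 8 (labelled step). The alkenyl–palladium bond may be protonated by methanol before the alkynyl group is transferred, giving the hydro-cyclised product, or the ring may close in the exo mode. The fallback uses the established boron-terminated version of the same cyclisation; it sets out from 5 and 17 and returns at 21. Alkyne 5 is diborated with bis(pinacolato)diboron and Pt(PPh3)4 in DMF at 80 °C to 4-methoxybenzyl (E)-4,5-bis(pinacolboryl)pent-4-enoate F1, in which the two boryl groups are cis. Compound 17 and F1, with the same zerovalent palladium catalyst in methanol, should give dienylboronate cyclohexenol F2, the less hindered terminal C–B bond transmetalating first. NaBO3·4H2O converts the remaining alkenyl–boron bond into the C3 ketone, giving keto alcohol F3. Dess–Martin periodinane gives enedione F4. HF·pyridine then removes the silyl group, after which the C1 hydroxyl and the C3 ketone should cyclodehydrate to 21.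

Step 11. PMB cations may re-alkylate the nucleophilic dienol ether carbon C4 or the resorcinol ring, and acid may promote loss of the C6 ester with aromatisation of the carbocycle. The fallback reverses the order of unmasking; it sets out from 19 and returns at 22. Compound 19 is treated with CF3CO2H and pentamethylbenzene under anhydrous conditions, which should remove the three PMB groups while the primary silyl ether survives, giving silyl-protected phenol acid F5. HF·pyridine then frees the C1 hydroxyl, which closes the pyran by conjugate addition to C3. The dienol ether therefore forms only after all benzyl cations are gone, and no π-acid is present that could divert the free carboxylic acid onto the alkyne.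

Step 4. The freshly formed epoxide may be opened by hydroxide or hydroperoxide during the telescoped work-up, the volatile product may be lost, and facial selectivity may erode with the small, very reactive α-chloro aldehyde. The fallback builds the epoxide stepwise from non-volatile intermediates; it sets out from 7 (through borane 8) and returns at 10. Commercial (tert-butyldimethylsilyloxy)acetaldehyde in place of 6 reacts with 8 to give, after oxidative work-up, silyl ether alcohol F6. n-Bu4NF gives diol F7. N-Tosylimidazole and NaH in THF sulfonylate the primary hydroxyl and close epoxide 10 under anhydrous conditions with retention at C6.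

**Further compounds**

F1 | step 8 | 4-methoxybenzyl (E)-4,5-bis(4,4,5,5-tetramethyl-1,3,2-dioxaborolan-2-yl)pent-4-enoate | COc1ccc(COC(=O)CC/C(B2OC(C)(C)C(C)(C)O2)=C/B2OC(C)(C)C(C)(C)O2)cc1
F2 | step 8 | (1R,6S)-4-[(tert-butyldimethylsilyloxy)methyl]-5-hydroxy-3-{(1E)-5-[(4-methoxybenzyl)oxy]-5-oxo-2-(4,4,5,5-tetramethyl-1,3,2-dioxaborolan-2-yl)pent-1-en-1-yl}-6-methylcyclohex-3-en-1-yl 2,4-bis[(4-methoxybenzyl)oxy]-6-methylbenzoate | Cc1cc(OCc2ccc(OC)cc2)cc(OCc2ccc(OC)cc2)c1C(=O)O[C@@H]1CC(/C=C(\B2OC(C)(C)C(C)(C)O2)CCC(=O)OCc2ccc(OC)cc2)=C(CO[Si](C)(C)C(C)(C)C)C(O)[C@@H]1C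
F3 | step 8 | (1R,6S)-4-[(tert-butyldimethylsilyloxy)methyl]-5-hydroxy-3-{5-[(4-methoxybenzyl)oxy]-2,5-dioxopentyl}-6-methylcyclohex-3-en-1-yl 2,4-bis[(4-methoxybenzyl)oxy]-6-methylbenzoate | Cc1cc(OCc2ccc(OC)cc2)cc(OCc2ccc(OC)cc2)c1C(=O)O[C@@H]1CC(CC(=O)CCC(=O)OCc2ccc(OC)cc2)=C(CO[Si](C)(C)C(C)(C)C)C(O)[C@@H]1C
F4 | step 8 | (1R,6R)-4-[(tert-butyldimethylsilyloxy)methyl]-3-{5-[(4-methoxybenzyl)oxy]-2,5-dioxopentyl}-6-methyl-5-oxocyclohex-3-en-1-yl 2,4-bis[(4-methoxybenzyl)oxy]-6-methylbenzoate | Cc1cc(OCc2ccc(OC)cc2)cc(OCc2ccc(OC)cc2)c1C(=O)O[C@@H]1CC(CC(=O)CCC(=O)OCc2ccc(OC)cc2)=C(CO[Si](C)(C)C(C)(C)C)C(=O)[C@@H]1C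
F5 | step 11 | 5-[(5R,6R)-2-[(tert-butyldimethylsilyloxy)methyl]-5-(2,4-dihydroxy-6-methylbenzoyloxy)-6-methyl-1-oxocyclohex-2-en-3-yl]pent-4-ynoic acid | Cc1cc(O)cc(O)c1C(=O)O[C@@H]1CC(C#CCCC(=O)O)=C(CO[Si](C)(C)C(C)(C)C)C(=O)[C@@H]1C
F6 | step 4 | (2S,3S)-1-(tert-butyldimethylsilyloxy)-3-methylpent-4-en-2-ol | C=C[C@H](C)[C@H](O)CO[Si](C)(C)C(C)(C)C
F7 | step 4 | (2S,3S)-3-methylpent-4-ene-1,2-diol | C=C[C@H](C)[C@H](O)CO
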